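**Retrosynthetic overview**

1. Rings: benzene ring A is bought; pyran ring B of the 2H-chromene is closed first (ring-closing metathesis, step 6) and butenolide ring C last (carbonylative lactonisation, step 16).
2. Ring C is traced back to a (Z)-γ-iodo allylic alcohol and then to propargylic alcohol 21, whose alkyne stands for C3=C4 of the lactone.
3. Key disconnection C5–CH2 (C5 of ring C to the allylic CH2 of the side chain): [2,3]-Wittig shift of ether 19, in which the future ring oxygen O1 ties the C9 alkyne fragment to the allylic carbon of the chromene fragment through a C–O bond that is not in the target.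
4. Enabling feature: C5 carries both O1 and the C4=C3 unit and is homoallylic to the C(CH3)=CH alkene, so O1–C5(–C4≡C3)–CH2–C(CH3)=CH is the retron of this shift; the carbinol centre of 12 is relayed to C5 while the E-alkene forms.
5. C2 of ring B comes from Pd-catalysed asymmetric O-allylation of salicylaldehyde 3 with geranyl carbonate 5; the side-chain terminus is then oxidised (SeO2) and transposed (Sharpless epoxidation, zinc opening) to 12.

Key step: step 14

Assumption: in step 4 one enantiomer of the ligand is taken to give the (S)-ether in useful excess from the (E)-carbonate; the sense of induction is not assigned in advance.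

**Route**

Step 1
Reactants: 1 2-methylhydroquinone
Product: 2 2-methyl-4-(triisopropylsilyloxy)phenol
Conditions: i-Pr3SiCl (1.0 equiv), imidazole, DMF, 0 °C to rt
Reagents that add atoms: triisopropylsilyl chloride, CC(C)[Si](Cl)(C(C)C)C(C)C
Why: Silyl ether formation; the bulky silyl chloride should select the hydroxyl without an ortho substituent and leave the one next to the methyl group free.

Step 2
Reactants: 2 2-methyl-4-(triisopropylsilyloxy)phenol
Product: 3 2-hydroxy-3-methyl-5-(triisopropylsilyloxy)benzaldehyde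
Conditions: MgCl2, Et3N, (CH2O)n, MeCN, reflux
Reagents that add atoms: paraformaldehyde (as formaldehyde), C=O
Why: Magnesium-mediated ortho-formylation of a phenol: formaldehyde is delivered within the magnesium phenoxide to the only free ortho position, and a second equivalent oxidises the benzylic alkoxide to the aldehyde.

Step 3
Reactants: 4 geraniol
Product: 5 geranyl methyl carbonate
Conditions: ClCO2Me, pyridine, CH2Cl2, 0 °C
Reagents that add atoms: methyl chloroformate, COC(Cl)=O
Why: Acylation of a primary allylic alcohol with a chloroformate; the E-alkene is not touched.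

Step 4
Reactants: 3 2-hydroxy-3-methyl-5-(triisopropylsilyloxy)benzaldehyde; 5 geranyl methyl carbonate
Product: 6 2-{[(3S)-3,7-dimethylocta-1,6-dien-3-yl]oxy}-3-methyl-5-(triisopropylsilyloxy)benzaldehyde
Conditions: Pd2(dba)3·CHCl3 (1 mol %), trans-N,N'-bis[2-(diphenylphosphino)benzoyl]cyclohexane-1,2-diamine (3 mol %, the enantiomer that gives the (3S)-ether), CH2Cl2, rt
Reagents that add atoms: none
Why: Palladium-catalysed asymmetric allylic alkylation (Tsuji–Trost O-alkylation of a phenol): ionisation with loss of CO2 and methoxide gives a 1,1-disubstituted π-allyl complex, the phenoxide attacks its more substituted terminus inside the chiral pocket of the ligand, and the ligand sets the tertiary ether stereocentre (S).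

Step 5
Reactants: 6 2-{[(3S)-3,7-dimethylocta-1,6-dien-3-yl]oxy}-3-methyl-5-(triisopropylsilyloxy)benzaldehyde
Product: 7 {4-[(3S)-3,7-dimethylocta-1,6-dien-3-yl]oxy-3-methyl-5-vinylphenoxy}triisopropylsilane
Conditions: Ph3PCH3Br, KOtBu, THF, 0 °C; then 6
Reagents that add atoms: methyltriphenylphosphonium bromide, C[P+](c1ccccc1)(c1ccccc1)c1ccccc1.[Br-]
Why: Wittig methylenation of an aromatic aldehyde; the quaternary ether centre has no acidic hydrogen and is not at risk.

Step 6
Reactants: 7 {4-[(3S)-3,7-dimethylocta-1,6-dien-3-yl]oxy-3-methyl-5-vinylphenoxy}triisopropylsilane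
Product: 8 (2S)-2,8-dimethyl-2-(4-methylpent-3-en-1-yl)-6-(triisopropylsilyloxy)-2H-chromene
Conditions: second-generation Grubbs catalyst (3 mol %), CH2Cl2 (0.01 M), 40 °C
Reagents that add atoms: none
Why: Ring-closing metathesis of the styrene with the vinyl group on the quaternary carbon closes pyran ring B as a six-membered ring with loss of ethene; the trisubstituted side-chain alkene should engage much more slowly, and the stereocentre is not touched.

Step 7
Reactants: 8 (2S)-2,8-dimethyl-2-(4-methylpent-3-en-1-yl)-6-(triisopropylsilyloxy)-2H-chromene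
Product: 9 (2E)-5-[(2S)-2,8-dimethyl-6-(triisopropylsilyloxy)-2H-chromen-2-yl]-2-methylpent-2-en-1-ol
Conditions: SeO2 (0.2 equiv), t-BuOOH, salicylic acid (cat.), CH2Cl2, rt
Reagents that add atoms: selenium dioxide, O=[Se]=O (oxygen donor, regenerated); tert-butyl hydroperoxide, CC(C)(C)OO (terminal oxidant)
Why: Selenium dioxide allylic oxidation (ene reaction, then [2,3]-shift) is selective for the E-methyl group of a trisubstituted terminal alkene; the chromene alkene has no allylic hydrogen.

Step 8
Reactants: 9 (2E)-5-[(2S)-2,8-dimethyl-6-(triisopropylsilyloxy)-2H-chromen-2-yl]-2-methylpent-2-en-1-ol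
Product: 10 [(2S,3S)-3-{2-[(2S)-2,8-dimethyl-6-(triisopropylsilyloxy)-2H-chromen-2-yl]ethyl}-2-methyloxiran-2-yl]methanol
Conditions: Ti(OiPr)4 (10 mol %), L-(+)-diethyl tartrate (12 mol %), t-BuOOH, 4 Å molecular sieves, CH2Cl2, −20 °C
Reagents that add atoms: tert-butyl hydroperoxide, CC(C)(C)OO
Why: Sharpless asymmetric epoxidation of a 2-methyl (E)-allylic alcohol: the titanium tartrate complex delivers oxygen to one face only, setting both oxirane centres (2S,3S) by reagent control, and it leaves alkenes without an allylic hydroxyl alone.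

Step 9
Reactants: 10 [(2S,3S)-3-{2-[(2S)-2,8-dimethyl-6-(triisopropylsilyloxy)-2H-chromen-2-yl]ethyl}-2-methyloxiran-2-yl]methanol
Product: 11 (2S)-2-{2-[(2S,3R)-3-(iodomethyl)-3-methyloxiran-2-yl]ethyl}-2,8-dimethyl-6-(triisopropylsilyloxy)-2H-chromene
Conditions: I2, PPh3, imidazole, Et2O/MeCN, 0 °C
Reagents that add atoms: iodine, II
Why: Appel-type iodination of a primary alcohol (SN2 at CH2); no stereocentre is involved, the changed descriptor only reflects the new priority of CH2I.

Step 10
Reactants: 11 (2S)-2-{2-[(2S,3R)-3-(iodomethyl)-3-methyloxiran-2-yl]ethyl}-2,8-dimethyl-6-(triisopropylsilyloxy)-2H-chromene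
Product: 12 (3S)-5-[(2S)-2,8-dimethyl-6-(triisopropylsilyloxy)-2H-chromen-2-yl]-2-methylpent-1-en-3-ol
Conditions: Zn dust, EtOH/H2O, 70 °C
Reagents that add atoms: none
Why: Reductive opening of a 2,3-epoxy iodide by zinc (β-elimination of the organozinc): only the C–O bond at the quaternary oxirane carbon breaks, so the oxirane CH centre becomes the (S)-carbinol of the transposed allylic alcohol with its spatial arrangement unchanged.

Step 11
Reactants: 13 propargyl alcohol; 14 5-bromo-2-methylpent-2-ene
Product: 16 7-methyloct-6-en-2-yn-1-ol, via dilithiated propargyl alcohol 15 (not isolated)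
Conditions: n-BuLi (2 equiv), THF/DMPU, −78 to 0 °C; then 14, 0 °C to rt; H2O
Reagents that add atoms: none
Why: Alkylation of a lithium acetylide (dianion of propargyl alcohol) with a primary bromide (SN2).

Step 12
Reactants: 16 7-methyloct-6-en-2-yn-1-ol
Product: 17 1-bromo-7-methyloct-6-en-2-yne
Conditions: CBr4, PPh3, CH2Cl2, 0 °C
Reagents that add atoms: carbon tetrabromide, BrC(Br)(Br)Br
Why: Appel bromination of a primary propargylic alcohol.

Step 13
Reactants: 12 (3S)-5-[(2S)-2,8-dimethyl-6-(triisopropylsilyloxy)-2H-chromen-2-yl]-2-methylpent-1-en-3-ol; 17 1-bromo-7-methyloct-6-en-2-yne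
Product: 19 (2S)-2,8-dimethyl-2-{(3S)-4-methyl-3-[(7-methyloct-6-en-2-yn-1-yl)oxy]pent-4-en-1-yl}-6-(triisopropylsilyloxy)-2H-chromene, via sodium alkoxide 18 (not isolated)
Conditions: NaH, THF/DMF, 0 °C; then 17, Bu4NI (cat.), 0 °C to rt
Reagents that add atoms: none
Why: Williamson ether synthesis: the alkoxide displaces the primary propargylic bromide (SN2) without breaking the carbinol C–O bond, so the (S) configuration is kept; this ether oxygen is the tether that later becomes the ring oxygen of the lactone.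

Step 14
Reactants: 19 (2S)-2,8-dimethyl-2-{(3S)-4-methyl-3-[(7-methyloct-6-en-2-yn-1-yl)oxy]pent-4-en-1-yl}-6-(triisopropylsilyloxy)-2H-chromene
Product: 21 (3E,6R)-1-[(2S)-2,8-dimethyl-6-(triisopropylsilyloxy)-2H-chromen-2-yl]-4,12-dimethyltrideca-3,11-dien-7-yn-6-ol, via α-lithio propargyl ether 20 (not isolated)
Conditions: n-BuLi (1.3 equiv), THF, −78 °C to −30 °C; H2O
Reagents that add atoms: none
Why: Lithiation at the OCH2 group flanked by oxygen and the alkyne gives the α-oxy propargyl lithium 20, which undergoes a concerted suprafacial [2,3]-sigmatropic shift through a five-membered envelope transition state: the carbanion carbon (future C5 of ring C) bonds to the =CH2 terminus while the allylic C–O bond breaks, so the two halves, until now held only by the ether oxygen, become joined by the C5–CH2 bond and the oxygen is released as the C5 alkoxide. The closest known reaction type is the [2,3]-Wittig rearrangement of propargyl ethers of secondary 2-methylallyl alcohols with 1,3-chirality transfer. No ring of the target is closed here; the cyclic array exists only in the transition state. The new stereocentre C5 is controlled by the carbinol centre of 19, which is destroyed in the process: with the chromenylethyl chain pseudo-equatorial and the alkynyl group exo (turned away from the 2-methyl group), the (S)-ether should give the (R)-alcohol. The step needs E geometry of the new trisubstituted alkene, lithiation at the right carbon and [2,3] over [1,2] shift; the pseudo-equatorial chain in the alkyne-stabilised (late) transition state favours E, the α-oxygen and the alkyne together direct lithiation, and the low temperature suppresses the radical [1,2] pathway.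

Step 15
Reactants: 21 (3E,6R)-1-[(2S)-2,8-dimethyl-6-(triisopropylsilyloxy)-2H-chromen-2-yl]-4,12-dimethyltrideca-3,11-dien-7-yn-6-ol
Product: 23 (3E,6R,7Z)-1-[(2S)-2,8-dimethyl-6-(triisopropylsilyloxy)-2H-chromen-2-yl]-8-iodo-4,12-dimethyltrideca-3,7,11-trien-6-ol, via cyclic alkenylaluminate 22 (not isolated)
Conditions: NaAlH2(OCH2CH2OCH3)2, THF, 0 °C to rt; then I2, THF, −78 °C
Reagents that add atoms: iodine, II
Why: Hydroxyl-directed trans-hydroalumination of a propargylic alcohol: hydride goes to the alkyne carbon next to the carbinol and aluminium to the distal carbon within a five-membered alkoxyaluminate, and iodine cleaves the C–Al bond with retention to give the (Z)-3-iodoallylic alcohol; the carbinol centre is not involved.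

Step 16
Reactants: 23 (3E,6R,7Z)-1-[(2S)-2,8-dimethyl-6-(triisopropylsilyloxy)-2H-chromen-2-yl]-8-iodo-4,12-dimethyltrideca-3,7,11-trien-6-ol
Product: 24 O-triisopropylsilyl tuberatolide B
Conditions: PdCl2(PPh3)2 (5 mol %), CO (1 atm), Et3N, MeCN, 50 °C
Reagents that add atoms: carbon monoxide, [C-]#[O+]
Why: Palladium-catalysed carbonylative lactonisation of a (Z)-γ-iodo allylic alcohol: oxidative addition, CO insertion and attack of the cis hydroxyl on the acylpalladium close butenolide ring C (five-membered, 5-exo-trig acyl substitution) with the ring alkene geometry already fixed.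

Step 17
Reactants: 24 O-triisopropylsilyl tuberatolide B
Product: 25 tuberatolide B
Conditions: Bu4NF, AcOH, THF, 0 °C
Reagents that add atoms: none
Why: Fluoride cleavage of an aryl silyl ether; buffering with acetic acid should prevent base-induced epimerisation at the γ-position (C5) of the butenolide.

**Compound list**

1 | 2-methylhydroquinone | Cc1cc(O)ccc1O | starting material
2 | 2-methyl-4-(triisopropylsilyloxy)phenol | Cc1cc(O[Si](C(C)C)(C(C)C)C(C)C)ccc1O | intermediate
3 | 2-hydroxy-3-methyl-5-(triisopropylsilyloxy)benzaldehyde | Cc1cc(O[Si](C(C)C)(C(C)C)C(C)C)cc(C=O)c1O | intermediate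
4 | geraniol | CC(C)=CCC/C(C)=C/CO | starting material
5 | geranyl methyl carbonate | CC(C)=CCC/C(C)=C/COC(=O)OC | intermediate
6 | 2-{[(3S)-3,7-dimethylocta-1,6-dien-3-yl]oxy}-3-methyl-5-(triisopropylsilyloxy)benzaldehyde | CC(C)=CCC[C@@](C)(C=C)Oc1c(C)cc(O[Si](C(C)C)(C(C)C)C(C)C)cc1C=O | intermediate
7 | {4-[(3S)-3,7-dimethylocta-1,6-dien-3-yl]oxy-3-methyl-5-vinylphenoxy}triisopropylsilane | CC(C)=CCC[C@@](C)(C=C)Oc1c(C)cc(O[Si](C(C)C)(C(C)C)C(C)C)cc1C=C | intermediate
8 | (2S)-2,8-dimethyl-2-(4-methylpent-3-en-1-yl)-6-(triisopropylsilyloxy)-2H-chromene | CC(C)=CCC[C@@]1(C)C=Cc2cc(O[Si](C(C)C)(C(C)C)C(C)C)cc(C)c2O1 | intermediate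
9 | (2E)-5-[(2S)-2,8-dimethyl-6-(triisopropylsilyloxy)-2H-chromen-2-yl]-2-methylpent-2-en-1-ol | OC/C(C)=C/CC[C@@]1(C)C=Cc2cc(O[Si](C(C)C)(C(C)C)C(C)C)cc(C)c2O1 | intermediate
10 | [(2S,3S)-3-{2-[(2S)-2,8-dimethyl-6-(triisopropylsilyloxy)-2H-chromen-2-yl]ethyl}-2-methyloxiran-2-yl]methanol | OC[C@]1(C)O[C@H]1CC[C@@]2(C)C=Cc3cc(O[Si](C(C)C)(C(C)C)C(C)C)cc(C)c3O2 | intermediate
11 | (2S)-2-{2-[(2S,3R)-3-(iodomethyl)-3-methyloxiran-2-yl]ethyl}-2,8-dimethyl-6-(triisopropylsilyloxy)-2H-chromene | IC[C@]1(C)O[C@H]1CC[C@@]2(C)C=Cc3cc(O[Si](C(C)C)(C(C)C)C(C)C)cc(C)c3O2 | intermediate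
12 | (3S)-5-[(2S)-2,8-dimethyl-6-(triisopropylsilyloxy)-2H-chromen-2-yl]-2-methylpent-1-en-3-ol | C=C(C)[C@@H](O)CC[C@@]1(C)C=Cc2cc(O[Si](C(C)C)(C(C)C)C(C)C)cc(C)c2O1 | intermediate
13 | propargyl alcohol | C#CCO | starting material
14 | 5-bromo-2-methylpent-2-ene | CC(C)=CCCBr | starting material
15 | dilithiated propargyl alcohol (not isolated) | [Li]C#CCO[Li] | intermediate
16 | 7-methyloct-6-en-2-yn-1-ol | CC(C)=CCCC#CCO | intermediate
17 | 1-bromo-7-methyloct-6-en-2-yne | CC(C)=CCCC#CCBr | intermediate
18 | sodium alkoxide of 12 (not isolated) | C=C(C)[C@@H]([O-])CC[C@@]1(C)C=Cc2cc(O[Si](C(C)C)(C(C)C)C(C)C)cc(C)c2O1.[Na+] | intermediate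
19 | (2S)-2,8-dimethyl-2-{(3S)-4-methyl-3-[(7-methyloct-6-en-2-yn-1-yl)oxy]pent-4-en-1-yl}-6-(triisopropylsilyloxy)-2H-chromene | C=C(C)[C@@H](OCC#CCCC=C(C)C)CC[C@@]1(C)C=Cc2cc(O[Si](C(C)C)(C(C)C)C(C)C)cc(C)c2O1 | intermediate
20 | α-lithio propargyl ether of 19 (not isolated; configuration at the lithiated carbon not defined) | C=C(C)[C@@H](OC([Li])C#CCCC=C(C)C)CC[C@@]1(C)C=Cc2cc(O[Si](C(C)C)(C(C)C)C(C)C)cc(C)c2O1 | intermediate
21 | (3E,6R)-1-[(2S)-2,8-dimethyl-6-(triisopropylsilyloxy)-2H-chromen-2-yl]-4,12-dimethyltrideca-3,11-dien-7-yn-6-ol | CC(C)=CCCC#C[C@H](O)C/C(C)=C/CC[C@@]1(C)C=Cc2cc(O[Si](C(C)C)(C(C)C)C(C)C)cc(C)c2O1 | intermediate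
22 | cyclic sodium alkenyl(alkoxy)bis(2-methoxyethoxy)aluminate from 21 (not isolated) | CC(C)=CCCC1=C[C@@H](C/C(C)=C/CC[C@@]2(C)C=Cc3cc(O[Si](C(C)C)(C(C)C)C(C)C)cc(C)c3O2)O[Al-]1(OCCOC)OCCOC.[Na+] | intermediate
23 | (3E,6R,7Z)-1-[(2S)-2,8-dimethyl-6-(triisopropylsilyloxy)-2H-chromen-2-yl]-8-iodo-4,12-dimethyltrideca-3,7,11-trien-6-ol | CC(C)=CCC/C(I)=C/[C@H](O)C/C(C)=C/CC[C@@]1(C)C=Cc2cc(O[Si](C(C)C)(C(C)C)C(C)C)cc(C)c2O1 | intermediate
24 | O-triisopropylsilyl tuberatolide B, (5R)-5-{(2E)-5-[(2S)-2,8-dimethyl-6-(triisopropylsilyloxy)-2H-chromen-2-yl]-2-methylpent-2-en-1-yl}-3-(4-methylpent-3-en-1-yl)furan-2(5H)-one | CC(C)=CCCC1=C[C@@H](C/C(C)=C/CC[C@@]2(C)C=Cc3cc(O[Si](C(C)C)(C(C)C)C(C)C)cc(C)c3O2)OC1=O | intermediate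
25 | tuberatolide B | CC(C)=CCCC1=C[C@@H](C/C(C)=C/CC[C@@]2(C)C=Cc3cc(O)cc(C)c3O2)OC1=O | target

**Step count and risks**

Total step count: 17. Longest linear sequence: 14 steps (steps 1, 2, 4 to 10, 13 to 17).

The three steps most likely to fail:

1. Step 14 (key step). The shift may run in part through the conformer with the chromenylethyl chain pseudo-axial, which gives the Z-alkene and at the same time the opposite configuration at C5; some [1,2]-shift may also compete.
   - Fallback: sets out from 12 and comes back at 24. It gives up the carbinol centre and separates the two tasks.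
   - Transfer vinylation of 12 (butyl vinyl ether, Pd(OCOCF3)2, 4,7-diphenyl-1,10-phenanthroline, Et3N, 75 °C) gives allyl vinyl ether F1.
   - Claisen rearrangement (xylene, 140 °C; chair with the chain equatorial) gives the (E)-γ,δ-unsaturated aldehyde F2, making the C5–CH2 bond by a [3,3] shift that is reliably E-selective.
   - L-Proline-catalysed α-aminoxylation with nitrosobenzene (CHCl3, 0 °C) gives the (R)-α-anilinooxy aldehyde F3 by catalyst control.
   - Without isolation, Z-selective Horner–Wadsworth–Emmons reaction with the sodium salt of diphenyl phosphonate F4 (from ethyl (diphenoxyphosphoryl)acetate, NaH and bromide 14) gives the (Z)-enoate F5.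
   - Zn/AcOH cleaves the N–O bond to hydroxy ester F6, which lactonises (pyridinium tosylate, cat.) to 24.

2. Step 4. The phenoxide is flanked by two ortho substituents and hydrogen-bonded to the aldehyde, so attack may drift to the primary allyl terminus (linear geranyl ether) and facial discrimination may be low.
   - Fallback: sets out from 2 and comes back at 8 (steps 2 to 6 are then not needed).
   - Chromenylation of 2 with citral (PhB(OH)2, propionic acid, toluene, reflux; condensation and oxa-6π-electrocyclisation at the one free ortho position) gives the racemic chromene F7.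
   - Kinetic resolution by Mn(salen)-catalysed (Jacobsen–Katsuki) epoxidation follows, with N,N'-bis(3,5-di-tert-butylsalicylidene)cyclohexane-1,2-diaminomanganese chloride, NaOCl and 4-phenylpyridine N-oxide in CH2Cl2 at 0 °C, run a little past half conversion. The catalyst enantiomer is the one that consumes the (R)-chromene faster; the (R)-chromene is removed as its 3,4-epoxide F8 and (S)-8 is recovered, at the cost of at least half of the material.

3. Step 15. Hydroalumination may be incomplete, the alkenylaluminate may be protonated before the iodine quench (giving the plain E-allylic alcohol), and iodine may attack the electron-rich alkenes.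
   - Fallback: sets out from 21 and comes back at 24 in one operation, with no new compound. Palladium-catalysed cyclocarbonylation of the propargylic alcohol (Pd(dba)2, 1,4-bis(diphenylphosphino)butane, CO/H2, CH2Cl2, 95 °C) places the carbonyl on the distal alkyne carbon and closes ring C directly.

**Further compounds**

F1 | step 14 | vinyl ether of 12, (2S)-2-[(3S)-3-(ethenyloxy)-4-methylpent-4-en-1-yl]-2,8-dimethyl-6-(triisopropylsilyloxy)-2H-chromene | C=C(C)[C@@H](OC=C)CC[C@@]1(C)C=Cc2cc(O[Si](C(C)C)(C(C)C)C(C)C)cc(C)c2O1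
F2 | step 14 | (4E)-7-[(2S)-2,8-dimethyl-6-(triisopropylsilyloxy)-2H-chromen-2-yl]-4-methylhept-4-enal | O=CCC/C(C)=C/CC[C@@]1(C)C=Cc2cc(O[Si](C(C)C)(C(C)C)C(C)C)cc(C)c2O1
F3 | step 14 | (2R,4E)-2-(anilinooxy)-7-[(2S)-2,8-dimethyl-6-(triisopropylsilyloxy)-2H-chromen-2-yl]-4-methylhept-4-enal | O=C[C@H](ONc1ccccc1)C/C(C)=C/CC[C@@]1(C)C=Cc2cc(O[Si](C(C)C)(C(C)C)C(C)C)cc(C)c2O1
F4 | step 14 | ethyl 2-(diphenoxyphosphoryl)-6-methylhept-5-enoate | CCOC(=O)C(CCC=C(C)C)P(=O)(Oc1ccccc1)Oc1ccccc1
F5 | step 14 | ethyl (2Z,4R,6E)-4-(anilinooxy)-9-[(2S)-2,8-dimethyl-6-(triisopropylsilyloxy)-2H-chromen-2-yl]-6-methyl-2-(4-methylpent-3-en-1-yl)nona-2,6-dienoate | CCOC(=O)/C(CCC=C(C)C)=C\[C@H](ONc1ccccc1)C/C(C)=C/CC[C@@]1(C)C=Cc2cc(O[Si](C(C)C)(C(C)C)C(C)C)cc(C)c2O1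
F6 | step 14 | ethyl (2Z,4R,6E)-9-[(2S)-2,8-dimethyl-6-(triisopropylsilyloxy)-2H-chromen-2-yl]-4-hydroxy-6-methyl-2-(4-methylpent-3-en-1-yl)nona-2,6-dienoate | CCOC(=O)/C(CCC=C(C)C)=C\[C@H](O)C/C(C)=C/CC[C@@]1(C)C=Cc2cc(O[Si](C(C)C)(C(C)C)C(C)C)cc(C)c2O1
F7 | step 4 | racemic 2,8-dimethyl-2-(4-methylpent-3-en-1-yl)-6-(triisopropylsilyloxy)-2H-chromene | CC(C)=CCCC1(C)C=Cc2cc(O[Si](C(C)C)(C(C)C)C(C)C)cc(C)c2O1
F8 | step 4 | 3,4-epoxide of the (2R)-chromene (oxirane centres not assigned) | CC(C)=CCC[C@@]1(C)Oc2c(C)cc(O[Si](C(C)C)(C(C)C)C(C)C)cc2C2OC12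
F0 | step 15 | none | none
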